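**Retrosynthetic overview**

1. The last C–C bond is C14–C15: Zr-catalysed carboalumination of a C13≡C14 alkyne, then Pd coupling with a separately made (Z)-iodomethylidene butenolide. The C18 aldehyde travels as a dioxolane and is released last.
2. 8α-OH/8β-CH3 and 6α-OH arise together from an exocyclic C8=C17 alkene bearing a 6α-acetyl group: one peracid step (α-face epoxidation plus Baeyer–Villiger oxidation), then LiAlH4.
3. Rings A and B are formed at the same time from an acyclic trienone with a single stereocentre (C4). An intramolecular Diels–Alder reaction makes C5–C10 and C6–C7 and sets C5, C6 and C10. The butenolide ring is built off-line and joined last.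
4. Enabling feature of the trienone: the diene C7=C8–C9=C10 is held by the C1–C2–C3 chain and quaternary C4 next to the (E)-enone C5=C6–C(O)CH3. C8 carries CH2SiMe3 (the latent C17 methylene), C10 carries the future angular methyl inside and the tether outside, the acetyl is the masked 6-OH, and CH3 versus 1,3-dioxolan-2-yl on C4 differentiates the two faces of C5=C6.
5. The trienone comes from a B-alkyl Suzuki–Miyaura coupling (C1–C10) of an allyl fragment with the (E)-enol triflate of an alkylated acetoacetate, then ester-to-allylsilane conversion. C4 is set by Pd-catalysed asymmetric allylic alkylation of isoprene monoepoxide.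

Key step: step 15

Numbering used below (labdane type): ring A = C1–C5 and C10, ring B = C5–C10; C18 is the oxidised carbon on C4 (α); C19 and C20 are the methyl carbons on C4 (β) and C10 (β); C17 is the carbon on C8; C11–C15 run from C9 to the butenolide; α is the face opposite the C10 methyl.

Assumption: the (1S,2S)-ligand of step 1 is taken to deliver the (S)-configured adduct; if the sense of induction proves opposite, the (1R,2R)-ligand is used and nothing else changes.

Remark: the 6α-hydroxy-18-aldehyde may equilibrate with its lactol; the open form drawn for the target is taken as the product.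

**Route**

Step 1
Reactants: 1 2-methyl-2-vinyloxirane (racemic); 2 dimethyl malonate
Product: 3 dimethyl 2-[(2S)-1-hydroxy-2-methylbut-3-en-2-yl]propanedioate
Conditions: Pd2(dba)3·CHCl3 (1 mol %), (1S,2S)-N,N′-bis[2-(diphenylphosphino)benzoyl]cyclohexane-1,2-diamine (3 mol %), CH2Cl2, rt
Reagents that add atoms: none
Why: Tsuji–Trost allylic alkylation run as a dynamic kinetic asymmetric transformation, in which the interconverting π-allyl-palladium intermediates from the racemic vinyl epoxide are attacked by the malonate at the more substituted terminus (delivery by ion pairing with the alkoxide set free on ionisation), so that the chiral ligand sets the quaternary C4 stereocentre.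

Step 2
Reactants: 3 dimethyl 2-[(2S)-1-hydroxy-2-methylbut-3-en-2-yl]propanedioate
Product: 5 (4R)-4-ethenyl-4-methyloxolan-2-one, via lactone ester 4 (not isolated)
Conditions: LiCl (3 equiv), H2O (2 equiv), DMSO, 150 °C; acidic work-up
Reagents that add atoms: none
Why: the neopentyl hydroxyl should close the γ-lactone onto one ester (gem-dialkyl effect) and the remaining β-dicarbonyl methyl ester is removed by Krapcho dealkoxycarbonylation, neither event touching the quaternary centre.

Step 3
Reactants: 5 (4R)-4-ethenyl-4-methyloxolan-2-one; 6 (2S)-but-3-en-2-ol (3 equiv)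
Product: 7 (4R)-4-[(1E,3S)-3-hydroxybut-1-en-1-yl]-4-methyloxolan-2-one
Conditions: RuCl2(H2IMes)(=CH-C6H4-2-O-i-Pr) (second-generation Hoveyda–Grubbs catalyst, 5 mol %), CH2Cl2, 40 °C
Reagents that add atoms: none
Why: olefin cross-metathesis between the hindered vinyl group, which does not homodimerise, and the allylic alcohol should give the thermodynamically favoured (E)-alkene, the carbinol stereocentre being brought in with the alcohol and erased later by oxidation.

Step 4
Reactants: 7 (4R)-4-[(1E,3S)-3-hydroxybut-1-en-1-yl]-4-methyloxolan-2-one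
Product: 8 (4R)-4-[(1E,3S)-3-{[tert-butyl(dimethyl)silyl]oxy}but-1-en-1-yl]-4-methyloxolan-2-one
Conditions: TBSCl, imidazole, DMF, rt
Reagents that add atoms: tert-butyldimethylsilyl chloride CC(C)(C)[Si](C)(C)Cl
Why: standard silylation of a secondary alcohol masks the future enone oxygen for the hydride, ylide and organometallic steps that follow.

Step 5
Reactants: 8 (4R)-4-[(1E,3S)-3-{[tert-butyl(dimethyl)silyl]oxy}but-1-en-1-yl]-4-methyloxolan-2-one
Product: 9 (4R)-4-[(1E,3S)-3-{[tert-butyl(dimethyl)silyl]oxy}but-1-en-1-yl]-4-methyloxolan-2-ol (both anomers)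
Conditions: i-Bu2AlH (1.1 equiv), CH2Cl2, −78 °C; aq. potassium sodium tartrate
Reagents that add atoms: none
Why: half-reduction of a γ-lactone stops at the stable aluminium lactolate at low temperature.

Step 6
Reactants: 9 (4R)-4-[(1E,3S)-3-{[tert-butyl(dimethyl)silyl]oxy}but-1-en-1-yl]-4-methyloxolan-2-ol
Product: 10 (2R)-2-[(1E,3S)-3-{[tert-butyl(dimethyl)silyl]oxy}but-1-en-1-yl]-2-methylpent-4-en-1-ol
Conditions: Ph3PCH3Br (3 equiv), KN(SiMe3)2 (2.9 equiv), THF, 0 °C → rt
Reagents that add atoms: methyltriphenylphosphonium bromide C[P+](c1ccccc1)(c1ccccc1)c1ccccc1.[Br-]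
Why: Wittig methylenation of the open hydroxy-aldehyde form of the lactol turns C2 and the ylide carbon into the allyl terminus (C2=C1) and frees the C18 hydroxyl.

Step 7
Reactants: 10 (2R)-2-[(1E,3S)-3-{[tert-butyl(dimethyl)silyl]oxy}but-1-en-1-yl]-2-methylpent-4-en-1-ol
Product: 11 (2R)-2-[(1E,3S)-3-{[tert-butyl(dimethyl)silyl]oxy}but-1-en-1-yl]-2-methylpent-4-enal
Conditions: Dess–Martin periodinane, NaHCO3, CH2Cl2, rt
Reagents that add atoms: none
Why: Dess–Martin oxidation of the neopentyl alcohol gives an aldehyde that has no α-hydrogen and therefore cannot epimerise or conjugate.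

Step 8
Reactants: 11 (2R)-2-[(1E,3S)-3-{[tert-butyl(dimethyl)silyl]oxy}but-1-en-1-yl]-2-methylpent-4-enal
Product: 12 tert-butyl{[(2S,3E,5R)-5-(1,3-dioxolan-2-yl)-5-methylocta-3,7-dien-2-yl]oxy}dimethylsilane
Conditions: 1,2-bis(trimethylsilyloxy)ethane, TMSOTf (cat.), CH2Cl2, −78 → −20 °C
Reagents that add atoms: 1,2-bis(trimethylsilyloxy)ethane C[Si](C)(C)OCCO[Si](C)(C)C
Why: aprotic silyl-triflate-catalysed acetalisation works on hindered aldehydes and spares the silyl ether, and it installs the branched C18 group that later shields one face of the dienophile.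

Step 9
Reactants: 13 ethyl 3-oxobutanoate; 14 (4-bromobut-1-yn-1-yl)trimethylsilane
Product: 15 ethyl 2-acetyl-6-(trimethylsilyl)hex-5-ynoate (racemic)
Conditions: NaH, THF–DMF, 0 °C; then 14, NaI (cat.), 60 °C
Reagents that add atoms: none
Why: C-alkylation of the acetoacetate anion with the primary homopropargylic bromide brings in C11–C14 of the side chain.

Step 10
Reactants: 15 ethyl 2-acetyl-6-(trimethylsilyl)hex-5-ynoate
Product: 16 ethyl (2E)-3-{[(trifluoromethyl)sulfonyl]oxy}-2-[4-(trimethylsilyl)but-3-yn-1-yl]but-2-enoate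
Conditions: aq. Me4NOH, Tf2O, toluene, 0 °C
Reagents that add atoms: trifluoromethanesulfonic anhydride O=S(=O)(OS(=O)(=O)C(F)(F)F)C(F)(F)F
Why: O-triflation of the β-keto ester enolate with a non-coordinating tetramethylammonium counter-ion should go through the non-chelated enolate and give the (E)-enol triflate (triflate trans to the ester), which fixes the geometry of the future C9=C10 bond.

Step 11
Reactants: 12 tert-butyl{[(2S,3E,5R)-5-(1,3-dioxolan-2-yl)-5-methylocta-3,7-dien-2-yl]oxy}dimethylsilane; 16 ethyl (2E)-3-{[(trifluoromethyl)sulfonyl]oxy}-2-[4-(trimethylsilyl)but-3-yn-1-yl]but-2-enoate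
Product: 18 ethyl (2E,7R,8E,10S)-10-{[tert-butyl(dimethyl)silyl]oxy}-7-(1,3-dioxolan-2-yl)-3,7-dimethyl-2-[4-(trimethylsilyl)but-3-yn-1-yl]undeca-2,8-dienoate, via alkylborane 17 (not isolated)
Conditions: 9-BBN-H (1.3 equiv), THF, rt; then 16, PdCl2(dppf) (5 mol %), AsPh3, Cs2CO3, DMF–H2O, rt
Reagents that add atoms: none
Why: 9-BBN hydroborates only the unhindered terminal alkene and the B-alkyl Suzuki–Miyaura coupling replaces the triflate with retention, which joins C1 to C10 with the tether trans and the methyl cis to the ester carbon.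

Step 12
Reactants: 18 ethyl (2E,7R,8E,10S)-10-{[tert-butyl(dimethyl)silyl]oxy}-7-(1,3-dioxolan-2-yl)-3,7-dimethyl-2-[4-(trimethylsilyl)but-3-yn-1-yl]undeca-2,8-dienoate
Product: 20 allylsilane diene (ester of 18 replaced by C(=CH2)CH2SiMe3), via bis-adduct carbinol 19 (not isolated)
Conditions: Me3SiCH2MgCl (6 equiv), CeCl3 (6 equiv), THF, −78 °C → rt; then SiO2, CH2Cl2
Reagents that add atoms: (trimethylsilyl)methylmagnesium chloride C[Si](C)(C)C[Mg]Cl
Why: cerium-mediated double addition to the hindered ester and Peterson elimination of the resulting β-hydroxysilane give the 2-(silylmethyl)-1,3-diene without touching the tetrasubstituted alkene geometry.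

Step 13
Reactants: 20 allylsilane diene
Product: 21 (2S,3E,5R,9E)-10-(but-3-yn-1-yl)-5-(1,3-dioxolan-2-yl)-5,9-dimethyl-11-[(trimethylsilyl)methyl]dodeca-3,9,11-trien-2-ol
Conditions: n-Bu4NF (3 equiv), AcOH (1 equiv), THF, 0 °C → rt
Reagents that add atoms: none
Why: fluoride cleaves the O–Si bond of the allylic silyl ether and the C(sp)–Si bond of the alkyne, whereas the allylic C(sp3)–SiMe3 bond is inert in the absence of an electrophile.

Step 14
Reactants: 21 (2S,3E,5R,9E)-10-(but-3-yn-1-yl)-5-(1,3-dioxolan-2-yl)-5,9-dimethyl-11-[(trimethylsilyl)methyl]dodeca-3,9,11-trien-2-ol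
Product: 22 (3E,5R,9E)-10-(but-3-yn-1-yl)-5-(1,3-dioxolan-2-yl)-5,9-dimethyl-11-[(trimethylsilyl)methyl]dodeca-3,9,11-trien-2-one
Conditions: MnO2 (activated, 20 equiv), CH2Cl2, rt; used at once
Reagents that add atoms: none
Why: MnO2 oxidises only the allylic alcohol on a neutral surface that the acid-sensitive allylsilane diene should tolerate, and it removes the auxiliary carbinol stereocentre.

Step 15
Reactants: 22 (3E,5R,9E)-10-(but-3-yn-1-yl)-5-(1,3-dioxolan-2-yl)-5,9-dimethyl-11-[(trimethylsilyl)methyl]dodeca-3,9,11-trien-2-one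
Product: 23 Diels–Alder adduct (trans-fused rings A and B with C8=C9; 6α-acetyl; allylsilane on C8)
Conditions: Me2AlCl (1.5 equiv), CH2Cl2, −78 → −20 °C
Reagents that add atoms: none
Why: Me2AlCl binds the enone carbonyl and the substrate should undergo a concerted, asynchronous [4+2] cycloaddition (type 1 intramolecular Diels–Alder reaction) in which the C5–C10 bond to the enone β-carbon runs ahead of the C6–C7 bond; the closest known reaction types are the alkylaluminium-chloride-promoted cyclisation of terminally activated 1,3,9-decatrienes to trans-decalins, including cases that create an angular methyl group, and Lewis-acid-promoted cycloadditions of 2-(silylmethyl)dienes with enones. Ring A closes through the C5–C10 bond with the C1–C3 tether in a chair and exo to the diene, and ring B is the cyclohexene made by the cycloaddition itself (C6–C7 and C5–C10, new C8=C9). C10 follows from the diene geometry fixed in steps 10 and 11 (methyl inside, tether outside), the trans relation of H5 and H6 from the (E)-enone, and the trans ring fusion with a 6α-acetyl group from the endo orientation of the complexed carbonyl. The absolute sense is relayed from C4: with C3 held near the plane of the dienophile by the tether, the diene should add to the face that carries the small methyl group and away from the branched 1,3-dioxolan-2-yl group, which puts that methyl axial and cis to the new C10 methyl. The step therefore needs endo over exo selectivity and this facial selectivity; the first is secured by the Lewis acid complex at low temperature and by the C9 substituent, which clashes with an endo tether, the second by the size difference at C4. The CH2SiMe3 group on C8 raises the diene HOMO, biases the 2,3-disubstituted diene towards the s-cis form and survives as an allylsilane for step 16.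

Step 16
Reactants: 23 Diels–Alder adduct
Product: 24 exocyclic alkene (C8=C17H2; 9α-H; 9β-but-3-ynyl; 6α-acetyl)
Conditions: CF3CO2H (2 equiv), CH2Cl2, 0 °C
Reagents that add atoms: none
Why: SE2′ protodesilylation of the allylsilane, in which the proton adds to C9 from the α-face (axial, opposite the C10 methyl) so that the side chain becomes β-equatorial and loss of silicon from the β-silyl cation leaves the exocyclic C8=C17 alkene.

Step 17
Reactants: 24 exocyclic alkene
Product: 26 6α-acetoxy-8α,17-epoxide, via epoxy ketone 25 (not isolated)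
Conditions: mCPBA (4 equiv), NaHCO3, CH2Cl2, 0 °C → rt
Reagents that add atoms: 3-chloroperoxybenzoic acid OOC(=O)c1cccc(Cl)c1
Why: the peracid should epoxidise the exocyclic alkene from the α-face (away from the axial C10 methyl), putting the oxygen on C8 α and C17 β, and then effect Baeyer–Villiger oxidation of the methyl ketone with migration of the secondary C6 with retention, while the terminal alkyne is inert.

Step 18
Reactants: 26 6α-acetoxy-8α,17-epoxide
Product: 27 6α,8α-diol (8β-CH3; 9β-but-3-ynyl; C18 as dioxolane)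
Conditions: LiAlH4, THF, 0 → 40 °C
Reagents that add atoms: none
Why: hydride opens the spiro-epoxide at the unhindered CH2 (C17), which leaves the 8α-oxygen as the tertiary alcohol and makes the 8β-methyl, and it cleaves the acetate to the 6α-alcohol.

Step 19
Reactants: 28 but-2-ynoic acid
Product: 29 (2Z)-3-iodobut-2-enoic acid
Conditions: NaI, AcOH, 115 °C
Reagents that add atoms: sodium iodide [Na+].[I-]
Why: anti hydroiodination of the ynoic acid places iodide at the β-carbon cis to the carboxyl group.

Step 20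
Reactants: 29 (2Z)-3-iodobut-2-enoic acid; 30 ethynyl(trimethyl)silane
Product: 32 (5Z)-4-methyl-5-[(trimethylsilyl)methylidene]furan-2(5H)-one, via enynoic acid 31 (not isolated)
Conditions: PdCl2(PPh3)2 (3 mol %), CuI (5 mol %), Et3N, MeCN, rt
Reagents that add atoms: none
Why: Sonogashira coupling gives the (Z)-enynoic acid, whose carboxylate adds anti across the metal-activated alkyne in a 5-exo-dig lactonisation, which places the silyl group cis to the ring oxygen (Z).

Step 21
Reactants: 32 (5Z)-4-methyl-5-[(trimethylsilyl)methylidene]furan-2(5H)-one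
Product: 33 (5Z)-5-(iodomethylidene)-4-methylfuran-2(5H)-one
Conditions: N-iodosuccinimide, MeCN, 0 °C → rt, dark
Reagents that add atoms: N-iodosuccinimide O=C1CCC(=O)N1I
Why: ipso-iododesilylation of the vinylsilane through the oxygen- and β-silicon-stabilised cation should proceed with retention and keep the (Z)-geometry.

Step 22
Reactants: 27 6α,8α-diol; 33 (5Z)-5-(iodomethylidene)-4-methylfuran-2(5H)-one
Product: 35 1,3-dioxolane acetal of the target, via alkenylalane 34 (not isolated)
Conditions: Me3Al (5 equiv), Cp2ZrCl2 (0.5 equiv), CH2Cl2, 0 °C → rt; volatiles removed; then 33, Pd(PPh3)4 (5 mol %), THF, rt; aq. potassium sodium tartrate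
Reagents that add atoms: trimethylaluminium C[Al](C)C
Why: Zr-catalysed carboalumination adds methyl and aluminium syn across the terminal alkyne (methyl to C13), which fixes the (13E)-alkene, and the alkenylalane couples with the alkenyl iodide under palladium catalysis (Negishi coupling) with retention at both partners, the two hydroxyls being carried as aluminium alkoxides.

Step 23
Reactants: 35 1,3-dioxolane acetal of the target
Product: 36 CNP0278517.1
Conditions: 1 M HCl, THF–H2O, rt
Reagents that add atoms: water O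
Why: acid hydrolysis of the dioxolane releases the non-enolisable C18 aldehyde under conditions that should leave the tertiary alcohol and the dienyl butenolide intact.

**Compound list**

1 | 2-methyl-2-vinyloxirane (isoprene monoepoxide, racemic) | CC1(CO1)C=C | starting material
2 | dimethyl malonate | COC(=O)CC(=O)OC | starting material
3 | dimethyl 2-[(2S)-1-hydroxy-2-methylbut-3-en-2-yl]propanedioate | COC(=O)C(C(=O)OC)[C@@](C)(CO)C=C | intermediate
4 | methyl (4S)-4-ethenyl-4-methyl-2-oxooxolane-3-carboxylate (C3 epimers; same spatial arrangement at C4 as in 5, the letter changes with the priorities) | COC(=O)C1C(=O)OC[C@@]1(C)C=C | intermediate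
5 | (4R)-4-ethenyl-4-methyloxolan-2-one | O=C1C[C@@](C)(CO1)C=C | intermediate
6 | (2S)-but-3-en-2-ol | C=C[C@H](C)O | starting material
7 | (4R)-4-[(1E,3S)-3-hydroxybut-1-en-1-yl]-4-methyloxolan-2-one | O=C1C[C@@](C)(CO1)/C=C/[C@H](C)O | intermediate
8 | (4R)-4-[(1E,3S)-3-{[tert-butyl(dimethyl)silyl]oxy}but-1-en-1-yl]-4-methyloxolan-2-one | O=C1C[C@@](C)(CO1)/C=C/[C@H](C)O[Si](C)(C)C(C)(C)C | intermediate
9 | (4R)-4-[(1E,3S)-3-{[tert-butyl(dimethyl)silyl]oxy}but-1-en-1-yl]-4-methyloxolan-2-ol (both anomers) | OC1C[C@@](C)(CO1)/C=C/[C@H](C)O[Si](C)(C)C(C)(C)C | intermediate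
10 | (2R)-2-[(1E,3S)-3-{[tert-butyl(dimethyl)silyl]oxy}but-1-en-1-yl]-2-methylpent-4-en-1-ol | C=CC[C@@](C)(CO)/C=C/[C@H](C)O[Si](C)(C)C(C)(C)C | intermediate
11 | (2R)-2-[(1E,3S)-3-{[tert-butyl(dimethyl)silyl]oxy}but-1-en-1-yl]-2-methylpent-4-enal | C=CC[C@@](C)(C=O)/C=C/[C@H](C)O[Si](C)(C)C(C)(C)C | intermediate
12 | tert-butyl{[(2S,3E,5R)-5-(1,3-dioxolan-2-yl)-5-methylocta-3,7-dien-2-yl]oxy}dimethylsilane | C=CC[C@@](C)(C1OCCO1)/C=C/[C@H](C)O[Si](C)(C)C(C)(C)C | intermediate
13 | ethyl 3-oxobutanoate (ethyl acetoacetate) | CCOC(=O)CC(C)=O | starting material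
14 | (4-bromobut-1-yn-1-yl)trimethylsilane | C[Si](C)(C)C#CCCBr | starting material
15 | ethyl 2-acetyl-6-(trimethylsilyl)hex-5-ynoate (racemic) | CCOC(=O)C(CCC#C[Si](C)(C)C)C(C)=O | intermediate
16 | ethyl (2E)-3-{[(trifluoromethyl)sulfonyl]oxy}-2-[4-(trimethylsilyl)but-3-yn-1-yl]but-2-enoate | CCOC(=O)/C(CCC#C[Si](C)(C)C)=C(\C)OS(=O)(=O)C(F)(F)F | intermediate
17 | 9-[(4R,5E,7S)-7-{[tert-butyl(dimethyl)silyl]oxy}-4-(1,3-dioxolan-2-yl)-4-methyloct-5-en-1-yl]-9-borabicyclo[3.3.1]nonane | C1CCC2CCCC1B2CCC[C@@](C)(C3OCCO3)/C=C/[C@H](C)O[Si](C)(C)C(C)(C)C | intermediate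
18 | ethyl (2E,7R,8E,10S)-10-{[tert-butyl(dimethyl)silyl]oxy}-7-(1,3-dioxolan-2-yl)-3,7-dimethyl-2-[4-(trimethylsilyl)but-3-yn-1-yl]undeca-2,8-dienoate | CCOC(=O)/C(CCC#C[Si](C)(C)C)=C(\C)CCC[C@@](C)(C1OCCO1)/C=C/[C@H](C)O[Si](C)(C)C(C)(C)C | intermediate
19 | tertiary carbinol from double addition to the ester of 18: the ester carbon carries OH and two CH2SiMe3 groups | C[Si](C)(C)CC(O)(C[Si](C)(C)C)/C(CCC#C[Si](C)(C)C)=C(\C)CCC[C@@](C)(C1OCCO1)/C=C/[C@H](C)O[Si](C)(C)C(C)(C)C | intermediate
20 | tert-butyl{[(2S,3E,5R,9E)-5-(1,3-dioxolan-2-yl)-5,9-dimethyl-10-[4-(trimethylsilyl)but-3-yn-1-yl]-11-[(trimethylsilyl)methyl]dodeca-3,9,11-trien-2-yl]oxy}dimethylsilane | C=C(C[Si](C)(C)C)/C(CCC#C[Si](C)(C)C)=C(\C)CCC[C@@](C)(C1OCCO1)/C=C/[C@H](C)O[Si](C)(C)C(C)(C)C | intermediate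
21 | (2S,3E,5R,9E)-10-(but-3-yn-1-yl)-5-(1,3-dioxolan-2-yl)-5,9-dimethyl-11-[(trimethylsilyl)methyl]dodeca-3,9,11-trien-2-ol | C=C(C[Si](C)(C)C)/C(CCC#C)=C(\C)CCC[C@@](C)(C1OCCO1)/C=C/[C@H](C)O | intermediate
22 | (3E,5R,9E)-10-(but-3-yn-1-yl)-5-(1,3-dioxolan-2-yl)-5,9-dimethyl-11-[(trimethylsilyl)methyl]dodeca-3,9,11-trien-2-one | C=C(C[Si](C)(C)C)/C(CCC#C)=C(\C)CCC[C@@](C)(C1OCCO1)/C=C/C(C)=O | intermediate
23 | Diels–Alder adduct: trans-fused rings A and B with C8=C9; 4β-CH3, 4α-(1,3-dioxolan-2-yl), 5α-H, 6α-acetyl, 8-CH2SiMe3, 9-(but-3-yn-1-yl), 10β-CH3 | C#CCCC=1[C@@]2(C)CCC[C@@](C)(C3OCCO3)[C@@H]2[C@@H](C(C)=O)CC=1C[Si](C)(C)C | intermediate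
24 | exocyclic alkene: trans-decalin with C8=C17H2; 4β-CH3, 4α-(1,3-dioxolan-2-yl), 5α-H, 6α-acetyl, 9α-H, 9β-(but-3-yn-1-yl), 10β-CH3 | C#CCC[C@@H]1[C@@]2(C)CCC[C@@](C)(C3OCCO3)[C@@H]2[C@@H](C(C)=O)CC1=C | intermediate
25 | 8α,17-epoxide of 24 (oxygen α on C8, C17 β; 6α-acetyl kept) | C#CCC[C@@H]1[C@@]2(C)CCC[C@@](C)(C3OCCO3)[C@@H]2[C@@H](C(C)=O)C[C@@]1(C4)O4 | intermediate
26 | 6α-acetoxy-8α,17-epoxide (otherwise as 25) | C#CCC[C@@H]1[C@@]2(C)CCC[C@@](C)(C3OCCO3)[C@@H]2[C@@H](OC(C)=O)C[C@@]1(C4)O4 | intermediate
27 | 6α,8α-diol: trans-decalin with 4β-CH3, 4α-(1,3-dioxolan-2-yl), 5α-H, 6α-OH, 8α-OH, 8β-CH3, 9β-(but-3-yn-1-yl), 10β-CH3 | C#CCC[C@@H]1[C@@]2(C)CCC[C@@](C)(C3OCCO3)[C@@H]2[C@@H](O)C[C@@]1(C)O | intermediate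
28 | but-2-ynoic acid | CC#CC(=O)O | starting material
29 | (2Z)-3-iodobut-2-enoic acid | C/C(I)=C/C(=O)O | intermediate
30 | ethynyl(trimethyl)silane | C#C[Si](C)(C)C | starting material
31 | (2Z)-3-methyl-5-(trimethylsilyl)pent-2-en-4-ynoic acid | C/C(C#C[Si](C)(C)C)=C/C(=O)O | intermediate
32 | (5Z)-4-methyl-5-[(trimethylsilyl)methylidene]furan-2(5H)-one | CC1=CC(=O)O/C1=C\[Si](C)(C)C | intermediate
33 | (5Z)-5-(iodomethylidene)-4-methylfuran-2(5H)-one | CC1=CC(=O)O/C1=C\I | intermediate
34 | (E)-alkenyl(dimethyl)alane from 27: C14 carries AlMe2, C13 the new methyl; both hydroxyls as dimethylaluminium alkoxides | C[Al](C)/C=C(\C)CC[C@@H]1[C@@]2(C)CCC[C@@](C)(C3OCCO3)[C@@H]2[C@@H](O[Al](C)C)C[C@@]1(C)O[Al](C)C | intermediate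
35 | target with C18 as 1,3-dioxolane (6α-OH, 8α-OH, complete (13E)-dienyl (Z)-ylidene butenolide side chain) | CC1=CC(=O)O/C1=C\C=C(/C)CC[C@@H]1[C@@]2(C)CCC[C@@](C)(C3OCCO3)[C@@H]2[C@@H](O)C[C@@]1(C)O | intermediate
36 | CNP0278517.1: 6α,8α-dihydroxy-18-al with the (13E)-dienyl (Z)-4-methyl-ylidene-butenolide side chain | CC1=CC(=O)O/C1=C\C=C(/C)CC[C@@H]1[C@@]2(C)CCC[C@@](C)(C=O)[C@@H]2[C@@H](O)C[C@@]1(C)O | target

**Totals**

Total step count: 23. Longest linear sequence: 18 steps (steps 1–8, 11–18, 22 and 23).

**Steps most likely to fail**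

1. Step 15. The exo transition state (cis ring fusion) or attack on the dioxolanyl face of the dienophile (wrong sense at C5, C6 and C10 relative to C4) may compete, or the Lewis acid may ionise or protodesilylate the allylsilane diene before it cyclises. Fallback (sets out from 22, returns at 24): the neutral complexed enone is replaced by a cationic dienophile (ionic Diels–Alder reaction). Treatment of 22 with 1,2-bis(trimethylsilyloxy)ethane, TMSOTf (cat.) and 2,6-di-tert-butyl-4-methylpyridine in CH2Cl2 at −78 °C should convert the enone in the flask into the trienone dioxolane F1. Its ionisation to a dioxolanylium-stabilised allyl cation is expected to trigger cyclisation at low temperature to the cyclised ketal F2. Brief treatment with TsOH in wet acetone should then release the methyl ketone and protodesilylate the allylsilane, which gives 24.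

2. Step 10. Enolisation and triflation of the α-substituted β-keto ester may lose (E)-selectivity because the chelated (Z)-enolate competes; after coupling this would put the tether inside and the methyl outside on the diene. Fallback (sets out from 12, returns at 18): the roles in the coupling are exchanged so that the geometry rests on the more dependable chelation-controlled triflation. Linear hydroformylation of the terminal alkene of 12 (Rh(acac)(CO)2, Xantphos, CO/H2, toluene, 60 °C) should give the aldehyde F3. Roskamp homologation (ethyl diazoacetate, SnCl2 cat., CH2Cl2) should give the β-keto ester F4. Alkylation with 14 (NaH, NaI, THF–DMF) should give the α-alkylated β-keto ester F5. Triflation of its lithium chelate (LiOTf, Et3N, Tf2O, CH2Cl2, −78 °C) should give the (Z)-enol triflate F6. Iron-catalysed cross-coupling with MeMgBr (Fe(acac)3, THF–NMP, −30 °C) would then put the methyl where the triflate was, cis to the ester, which is 18.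

3. Step 22. Carboalumination may stall in the presence of two aluminium alkoxides, or the alkenylalane and residual aluminium reagents may attack the lactone of 33 or be protonated before the coupling. Fallback (sets out from 27, returns at 35): the butenolide is built last instead of being coupled as a unit. The carboalumination of 27 is quenched with I2 to give the (E)-vinyl iodide F7. Sonogashira coupling with 30 (PdCl2(PPh3)2, CuI, Et3N) should give the silyl enyne F8, and K2CO3 in MeOH the terminal enyne F9. Coupling of F9 with 29 under the conditions of step 20 is expected to pass through the dienynoic acid F10, which lactonises in the flask to 35.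

Further compounds
F1 | step 15 | ethylene ketal of the ketone of 22 (2-methyl-2-alkenyl-1,3-dioxolane, formed in the flask) | C=C(C[Si](C)(C)C)/C(CCC#C)=C(\C)CCC[C@@](C)(C1OCCO1)/C=C/C1(C)OCCO1
F2 | step 15 | ethylene ketal of the acetyl group of 23 | C#CCCC=1[C@@]2(C)CCC[C@@](C)(C3OCCO3)[C@@H]2[C@@H](C4(C)OCCO4)CC=1C[Si](C)(C)C
F3 | step 10 | (5R,6E,8S)-8-{[tert-butyl(dimethyl)silyl]oxy}-5-(1,3-dioxolan-2-yl)-5-methylnon-6-enal | O=CCCC[C@@](C)(C1OCCO1)/C=C/[C@H](C)O[Si](C)(C)C(C)(C)C
F4 | step 10 | ethyl (7R,8E,10S)-10-{[tert-butyl(dimethyl)silyl]oxy}-7-(1,3-dioxolan-2-yl)-7-methyl-3-oxoundec-8-enoate | CCOC(=O)CC(=O)CCC[C@@](C)(C1OCCO1)/C=C/[C@H](C)O[Si](C)(C)C(C)(C)C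
F5 | step 10 | F4 alkylated at C2 with the 4-(trimethylsilyl)but-3-yn-1-yl group (C2 epimers) | CCOC(=O)C(CCC#C[Si](C)(C)C)C(=O)CCC[C@@](C)(C1OCCO1)/C=C/[C@H](C)O[Si](C)(C)C(C)(C)C
F6 | step 10 | (Z)-enol triflate of F5 (triflate cis to the ester) | CCOC(=O)/C(CCC#C[Si](C)(C)C)=C(\OS(=O)(=O)C(F)(F)F)CCC[C@@](C)(C1OCCO1)/C=C/[C@H](C)O[Si](C)(C)C(C)(C)C
F7 | step 22 | (E)-vinyl iodide from 27 (C13 methyl, C14 iodide) | I/C=C(\C)CC[C@@H]1[C@@]2(C)CCC[C@@](C)(C3OCCO3)[C@@H]2[C@@H](O)C[C@@]1(C)O
F8 | step 22 | (E)-enyne with C-silylated terminus | C[Si](C)(C)C#C/C=C(\C)CC[C@@H]1[C@@]2(C)CCC[C@@](C)(C3OCCO3)[C@@H]2[C@@H](O)C[C@@]1(C)O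
F9 | step 22 | terminal (E)-enyne | C#C/C=C(\C)CC[C@@H]1[C@@]2(C)CCC[C@@](C)(C3OCCO3)[C@@H]2[C@@H](O)C[C@@]1(C)O
F10 | step 22 | (2Z)-dienynoic acid formed in the flask before lactonisation | OC(=O)/C=C(/C)C#C/C=C(\C)CC[C@@H]1[C@@]2(C)CCC[C@@](C)(C3OCCO3)[C@@H]2[C@@H](O)C[C@@]1(C)O
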